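The 3,7-dioxabicyclo[3.3.0]octane core (C1 carbinol bridgehead, C2, O3, C4, C5 bridgehead, C6, O7, C8; ring A = C5–C6–O7–C8–C1, ring B = C1–C2–O3–C4–C5) is trans-fused and carries both ether oxygens on the benzylic stereocentres C2 and C6, whereas C4 and C8 are primary carbons. It is therefore cut at O3–C4 and O7–C8. One base treatment closes ring B and then ring A from an open-chain 1,4-diaryl-1,4-diol by two 5-exo-tet alkoxide displacements of primary tosylates that touch no stereocentre. The precursor already holds C1, C2, C5 and C6 in their final configuration and has the C1 oxygen blocked as a tert-butyldimethylsilyl ether.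

Key step: step 17

Remark (abbreviations): TBS = tert-butyldimethylsilyl, TBSO = its oxy group, Ar = 3,4-dimethoxyphenyl; the core numbering above is used for all intermediates, open-chain ones included.

Remark (assumption): ester 5 is used as the racemate because its stereocentre becomes trigonal in step 6; hence 7 is a pair of epimers, 18 a pair of carbinol epimers that converge in step 12, and 21 a mixture of lactol anomers that converge in step 14.

Remark (design of the precursor): the C1 oxygen is silylated at the lactone stage, before any benzylic hydroxyl exists, since a tertiary hydroxyl cannot be silylated selectively beside two secondary ones. It carries TBS because a smaller silyl group would shift more readily to the neighbouring C2 and C6 alkoxides of the key step. C2 is made by aryl addition to an aldehyde and C6 by hydride addition to an aryl ketone, the pairing for which the Felkin–Anh model gives the required configuration at both centres. The electron-rich benzylic carbinols never meet unbuffered acid.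

Step 1
Reactants: 1 (R)-but-3-yn-2-ol
Product: 2 (4R)-pent-2-yne-1,4-diol
Conditions: n-BuLi (2.2 equiv), THF, −78 °C; (CH2O)n, −78 °C → rt; H2O
Reagents that add atoms: formaldehyde (as paraformaldehyde), C=O
Why: Alkynylation of formaldehyde by the lithium acetylide of the alkoxide adds the future C4, and the carbinol carbon is not involved and stays R.

Step 2
Reactants: 2 (4R)-pent-2-yne-1,4-diol
Product: 3 (2E,4R)-pent-2-ene-1,4-diol
Conditions: LiAlH4 (2 equiv), THF, 0 °C → reflux; H2O, aq. NaOH
Reagents that add atoms: none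
Why: Trans-hydroalumination of a propargylic alkoxide followed by protonolysis should give only the E-alkene that the chair transition state of step 6 needs, with the stereocentre untouched.

Step 3
Reactants: 3 (2E,4R)-pent-2-ene-1,4-diol
Product: 4 (2R,3E)-5-(TBSO)pent-3-en-2-ol
Conditions: t-BuMe2SiCl (1.0 equiv), imidazole, CH2Cl2, −20 → 0 °C
Reagents that add atoms: tert-butyldimethylsilyl chloride, CC(C)(C)[Si](C)(C)Cl
Why: Silylation with a bulky chlorosilane is much faster at the primary than at the secondary allylic hydroxyl, so the future C4 oxygen is masked and the secondary hydroxyl stays free.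

Step 4
Reactants: 5 methyl 2,2-dimethyl-1,3-dioxolane-4-carboxylate (racemic)
Product: 6 potassium 2,2-dimethyl-1,3-dioxolane-4-carboxylate (racemic)
Conditions: KOH (1.0 equiv), MeOH, 0 °C → rt; evaporation
Reagents that add atoms: potassium hydroxide, [K+].[OH-]
Why: Saponification of the methyl ester leaves the base-stable acetal intact and gives the salt, which is used without liberating the acid-labile free acid.

Step 5
Reactants: 6 potassium 2,2-dimethyl-1,3-dioxolane-4-carboxylate; 4 (2R,3E)-5-(TBSO)pent-3-en-2-ol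
Product: 7 (2R,3E)-5-(TBSO)pent-3-en-2-yl 2,2-dimethyl-1,3-dioxolane-4-carboxylate (both epimers at the dioxolane carbon)
Conditions: EDC·HCl (1.3 equiv), DMAP (0.2 equiv), CH2Cl2, 0 °C → rt
Reagents that add atoms: none
Why: Carbodiimide (Steglich-type) esterification acylates the hydroxyl oxygen without breaking the C–O bond of the carbinol, so the R centre is retained.

Step 6
Reactants: 7 (2R,3E)-5-(TBSO)pent-3-en-2-yl 2,2-dimethyl-1,3-dioxolane-4-carboxylate
Product: 10 (4S)-4-[(2R,3E)-1-(TBSO)pent-3-en-2-yl]-2,2-dimethyl-1,3-dioxolane-4-carboxylic acid, via silyl ketene acetal 8 (not isolated), via trimethylsilyl ester 9 (not isolated)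
Conditions: Me3SiCl, Et3N, THF, −78 °C; LiN(i-Pr)2 (1.3 equiv), −78 °C, 1 h; → rt, then 45 °C; aq. citric acid (pH 4)
Reagents that add atoms: none
Why: Ireland–Claisen rearrangement, in which deprotonation with lithium bridging the carbonyl and the ring oxygen on C1 and immediate O-silylation (which outruns β-elimination) should give the Z ketene acetal 8, whose [3,3] shift through a chair with the allylic methyl and the E-alkene substituent equatorial forms the C1–C5 bond on one face and so sets C1 and C5 in the relation that becomes the trans ring fusion, the absolute sense coming from the R carbinol.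

Step 7
Reactants: 10 (4S)-4-[(2R,3E)-1-(TBSO)pent-3-en-2-yl]-2,2-dimethyl-1,3-dioxolane-4-carboxylic acid
Product: 12 (3S,4R)-3-hydroxy-3-(hydroxymethyl)-4-[(1E)-prop-1-en-1-yl]oxolan-2-one, via trihydroxy acid 11 (not isolated)
Conditions: 3 M HCl (aq.)–THF 1:3, rt → 40 °C; evaporation from toluene
Reagents that add atoms: none
Why: Acid hydrolysis of the acetal and of the primary silyl ether is followed by lactonisation of the C4 hydroxyl onto the C2 acid, which keeps C2 distinct from C8, masks O4 and C2 together and involves no stereocentre.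

Step 8
Reactants: 12 (3S,4R)-3-hydroxy-3-(hydroxymethyl)-4-[(1E)-prop-1-en-1-yl]oxolan-2-one
Product: 13 (3S,4R)-3-(TBSO)-3-(TBSO-methyl)-4-[(1E)-prop-1-en-1-yl]oxolan-2-one
Conditions: t-BuMe2SiOTf (3.5 equiv), 2,6-lutidine (6 equiv), CH2Cl2, 0 → 35 °C
Reagents that add atoms: tert-butyldimethylsilyl trifluoromethanesulfonate, CC(C)(C)[Si](C)(C)OS(=O)(=O)C(F)(F)F
Why: Silylation with a silyl triflate and a hindered pyridine base is strong enough for the tertiary C1 hydroxyl as well as the primary C8 hydroxyl, so O1 is protected before any benzylic hydroxyl exists.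

Step 9
Reactants: 13 (3S,4R)-3-(TBSO)-3-(TBSO-methyl)-4-[(1E)-prop-1-en-1-yl]oxolan-2-one
Product: 15 (3R,4S)-4-(TBSO)-4-(TBSO-methyl)-5-oxooxolane-3-carbaldehyde, via ozonide 14 (not isolated)
Conditions: O3, CH2Cl2, −78 °C; PPh3 (1.2 equiv), −78 °C → rt; used crude
Reagents that add atoms: ozone, [O-][O+]=O
Why: Ozonolysis with reductive work-up cleaves the only C=C bond (no arene is present yet) to the C6 aldehyde under neutral conditions, which spares the α-stereocentre C5.

Step 10
Reactants: 16 4-bromo-1,2-dimethoxybenzene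
Product: 17 (3,4-dimethoxyphenyl)magnesium bromide (THF solution)
Conditions: Mg turnings (1.2 equiv), I2 (cat.), THF, rt → 40 °C; titrated, kept under argon
Reagents that add atoms: magnesium, [Mg]
Why: Grignard reagent formation by insertion of magnesium into the aryl C–Br bond gives one titrated stock solution, portions of which serve the two aryl additions of steps 11 and 14.

Step 11
Reactants: 15 (3R,4S)-4-(TBSO)-4-(TBSO-methyl)-5-oxooxolane-3-carbaldehyde; 17 (3,4-dimethoxyphenyl)magnesium bromide
Product: 18 (3S,4S)-3-(TBSO)-3-(TBSO-methyl)-4-[(3,4-dimethoxyphenyl)(hydroxy)methyl]oxolan-2-one (both carbinol epimers)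
Conditions: 17 (1.3 equiv), THF, −78 °C; H2O at −78 °C
Reagents that add atoms: none
Why: Grignard addition to the aldehyde at low temperature is much faster than attack on the hindered α-quaternary lactone, the cold quench keeps the magnesium alkoxide from opening the lactone, and the new carbinol centre is formed without control because it is removed again in step 12.

Step 12
Reactants: 18 (3S,4S)-3-(TBSO)-3-(TBSO-methyl)-4-[(3,4-dimethoxyphenyl)(hydroxy)methyl]oxolan-2-one
Product: 19 (3S,4R)-4-(3,4-dimethoxybenzoyl)-3-(TBSO)-3-(TBSO-methyl)oxolan-2-one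
Conditions: Dess–Martin periodinane (1.5 equiv), CH2Cl2, 0 °C → rt
Reagents that add atoms: none
Why: Dess–Martin oxidation converts the secondary benzylic alcohol into the aryl ketone under non-basic conditions, which avoids enolisation at C5 and β-elimination of the lactone oxygen.

Step 13
Reactants: 19 (3S,4R)-4-(3,4-dimethoxybenzoyl)-3-(TBSO)-3-(TBSO-methyl)oxolan-2-one
Product: 21 (2RS,3S,4S)-3-(TBSO)-3-(TBSO-methyl)-4-[(R)-(3,4-dimethoxyphenyl)(hydroxy)methyl]oxolan-2-ol (lactol anomers), via hydroxy lactone 20 (not isolated)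
Conditions: i-Bu2AlH (3.5 equiv), CH2Cl2, −78 °C, 2 h; aq. potassium sodium tartrate
Reagents that add atoms: none
Why: Hydride reduction in which i-Bu2AlH reduces the aryl ketone and stops the lactone at the lactol (stable aluminium hemiacetal at −78 °C), and by the Felkin–Anh model hydride should reach C6 anti to the quaternary C1, the largest group on C5, which gives the R carbinol required at C6.

Step 14
Reactants: 21 (2RS,3S,4S)-3-(TBSO)-3-(TBSO-methyl)-4-[(R)-(3,4-dimethoxyphenyl)(hydroxy)methyl]oxolan-2-ol; 17 (3,4-dimethoxyphenyl)magnesium bromide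
Product: 23 (1S,2S,3S,4R)-2-(TBSO)-2-(TBSO-methyl)-1,4-bis(3,4-dimethoxyphenyl)-3-(hydroxymethyl)butane-1,4-diol, via open-chain aldehyde 22 (not isolated)
Conditions: 17 (5 equiv), THF, −20 → 0 °C; H2O
Reagents that add atoms: none
Why: Grignard addition to a lactol through its ring-opened aldehyde 22, where by the polar Felkin–Anh model the aryl group should enter anti to the C1–O(silyl) bond and past the small C8 methylene instead of the branched C5, which gives the S carbinol at C2, the silyl ether being unable to chelate and the cold conditions keeping the silyl group on O1.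

Step 15
Reactants: 23 (1S,2S,3S,4R)-2-(TBSO)-2-(TBSO-methyl)-1,4-bis(3,4-dimethoxyphenyl)-3-(hydroxymethyl)butane-1,4-diol
Product: 24 (1S,2S,3S,4R)-2-(TBSO)-1,4-bis(3,4-dimethoxyphenyl)-2,3-bis(hydroxymethyl)butane-1,4-diol
Conditions: HF·pyridine, pyridine (excess), THF, 0 °C → rt
Reagents that add atoms: none
Why: Fluoride-induced desilylation should remove the primary silyl ether on C8 far faster than the tertiary one on C1, and the pyridine-buffered medium does not ionise the electron-rich benzylic carbinols.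

Step 16
Reactants: 24 (1S,2S,3S,4R)-2-(TBSO)-1,4-bis(3,4-dimethoxyphenyl)-2,3-bis(hydroxymethyl)butane-1,4-diol
Product: 25 (1S,2S,3S,4R)-2-(TBSO)-1,4-bis(3,4-dimethoxyphenyl)-2,3-bis[(4-methylphenyl)sulfonyloxymethyl]butane-1,4-diol
Conditions: TsCl (2.3 equiv), Et3N (5 equiv), Me3N·HCl (0.2 equiv), CH2Cl2, −10 → 0 °C; used at once
Reagents that add atoms: 4-methylbenzenesulfonyl chloride, Cc1ccc(cc1)S(Cl)(=O)=O
Why: Sulfonylation at low temperature is selective for the two primary hydroxyls (C4, C8) over the hindered secondary benzylic ones and should give the open-chain cyclisation precursor.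

Step 17
Reactants: 25 (1S,2S,3S,4R)-2-(TBSO)-1,4-bis(3,4-dimethoxyphenyl)-2,3-bis[(4-methylphenyl)sulfonyloxymethyl]butane-1,4-diol
Product: 27 tert-butyl{[(1S,2S,5S,6R)-2,6-bis(3,4-dimethoxyphenyl)-3,7-dioxabicyclo[3.3.0]octan-1-yl]oxy}dimethylsilane, via monocyclic tosylate 26 (not isolated)
Conditions: NaH (4 equiv), THF, 0 °C → rt (ring B), then 45 °C (ring A)
Reagents that add atoms: none
Why: NaH turns the C2 and C6 hydroxyls into sodium alkoxides, each of which attacks a primary carbon four atoms away with loss of tosylate; this is an intramolecular Williamson ether synthesis, the closest known type being the base closure of 1,4-diol monosulfonates to oxolanes. Ring B should close first by 5-exo-tet attack of O3 on the unhindered C4 to give monocycle 26, and ring A then closes by 5-exo-tet attack of O7 on the neopentyl C8, a slower displacement that builds the trans-fusion strain and is carried by its irreversibility. No stereocentre is formed or broken, because both displacements occur at CH2 groups, so C1, C2, C5 and C6 arrive as set in steps 6, 13 and 14. The step needs chemoselectivity among the oxygen nucleophiles: each alkoxide can reach the other tosylate only through a four-membered transition state, so ring size secures O3→C4 and O7→C8. The silyl ether on O1 prevents closure of a C1–C8 oxirane, and a bulky silyl group on a tertiary oxygen is chosen because it is slow to shift to the neighbouring alkoxides.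

Step 18
Reactants: 27 tert-butyl{[(1S,2S,5S,6R)-2,6-bis(3,4-dimethoxyphenyl)-3,7-dioxabicyclo[3.3.0]octan-1-yl]oxy}dimethylsilane
Product: 28 (1S,2S,5S,6R)-2,6-bis(3,4-dimethoxyphenyl)-3,7-dioxabicyclo[3.3.0]octan-1-ol (target)
Conditions: Bu4NF (3 equiv), THF, rt → 50 °C
Reagents that add atoms: none
Why: Fluoride-mediated desilylation cleaves only the Si–O bond of the tertiary silyl ether under non-acidic conditions, so the benzylic ethers and all four stereocentres stay untouched.

Compound list
1 | (R)-but-3-yn-2-ol | C[C@@H](O)C#C | starting material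
2 | (4R)-pent-2-yne-1,4-diol | C[C@@H](O)C#CCO | intermediate
3 | (2E,4R)-pent-2-ene-1,4-diol | C[C@@H](O)/C=C/CO | intermediate
4 | (2R,3E)-5-(TBSO)pent-3-en-2-ol | C[C@@H](O)/C=C/CO[Si](C)(C)C(C)(C)C | intermediate
5 | methyl 2,2-dimethyl-1,3-dioxolane-4-carboxylate (racemic) | COC(=O)C1COC(C)(C)O1 | starting material
6 | potassium 2,2-dimethyl-1,3-dioxolane-4-carboxylate (racemic) | [K+].[O-]C(=O)C1COC(C)(C)O1 | intermediate
7 | (2R,3E)-5-(TBSO)pent-3-en-2-yl 2,2-dimethyl-1,3-dioxolane-4-carboxylate (both epimers at the dioxolane carbon) | C[C@@H](OC(=O)C1COC(C)(C)O1)/C=C/CO[Si](C)(C)C(C)(C)C | intermediate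
8 | Z silyl ketene acetal of 7 (Me3SiO cis to the ring oxygen, allyloxy cis to the ring CH2) | C[C@@H](O/C(O[Si](C)(C)C)=C1\COC(C)(C)O1)/C=C/CO[Si](C)(C)C(C)(C)C | intermediate (not isolated)
9 | trimethylsilyl (4S)-4-[(2R,3E)-1-(TBSO)pent-3-en-2-yl]-2,2-dimethyl-1,3-dioxolane-4-carboxylate | C[Si](C)(C)OC(=O)[C@@]1(COC(C)(C)O1)[C@@H](CO[Si](C)(C)C(C)(C)C)/C=C/C | intermediate (not isolated)
10 | (4S)-4-[(2R,3E)-1-(TBSO)pent-3-en-2-yl]-2,2-dimethyl-1,3-dioxolane-4-carboxylic acid | OC(=O)[C@@]1(COC(C)(C)O1)[C@@H](CO[Si](C)(C)C(C)(C)C)/C=C/C | intermediate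
11 | (2S,3R,4E)-2-hydroxy-2,3-bis(hydroxymethyl)hex-4-enoic acid | OC(=O)[C@@](O)(CO)[C@@H](CO)/C=C/C | intermediate (not isolated)
12 | (3S,4R)-3-hydroxy-3-(hydroxymethyl)-4-[(1E)-prop-1-en-1-yl]oxolan-2-one | O=C1OC[C@@H](/C=C/C)[C@]1(O)CO | intermediate
13 | (3S,4R)-3-(TBSO)-3-(TBSO-methyl)-4-[(1E)-prop-1-en-1-yl]oxolan-2-one | O=C1OC[C@@H](/C=C/C)[C@]1(O[Si](C)(C)C(C)(C)C)CO[Si](C)(C)C(C)(C)C | intermediate
14 | (3S,4R)-3-(TBSO)-3-(TBSO-methyl)-4-(5-methyl-1,2,4-trioxolan-3-yl)oxolan-2-one (ozonide, isomers at the trioxolane carbons) | O=C1OC[C@@H](C2OOC(C)O2)[C@]1(O[Si](C)(C)C(C)(C)C)CO[Si](C)(C)C(C)(C)C | intermediate (not isolated)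
15 | (3R,4S)-4-(TBSO)-4-(TBSO-methyl)-5-oxooxolane-3-carbaldehyde | O=C1OC[C@@H](C=O)[C@]1(O[Si](C)(C)C(C)(C)C)CO[Si](C)(C)C(C)(C)C | intermediate
16 | 4-bromo-1,2-dimethoxybenzene | COc1ccc(Br)cc1OC | starting material
17 | (3,4-dimethoxyphenyl)magnesium bromide (THF solution) | COc1ccc([Mg]Br)cc1OC | intermediate
18 | (3S,4S)-3-(TBSO)-3-(TBSO-methyl)-4-[(3,4-dimethoxyphenyl)(hydroxy)methyl]oxolan-2-one (both carbinol epimers) | O=C1OC[C@@H](C(O)c2ccc(OC)c(OC)c2)[C@]1(O[Si](C)(C)C(C)(C)C)CO[Si](C)(C)C(C)(C)C | intermediate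
19 | (3S,4R)-4-(3,4-dimethoxybenzoyl)-3-(TBSO)-3-(TBSO-methyl)oxolan-2-one | O=C1OC[C@@H](C(=O)c2ccc(OC)c(OC)c2)[C@]1(O[Si](C)(C)C(C)(C)C)CO[Si](C)(C)C(C)(C)C | intermediate
20 | (3S,4S)-3-(TBSO)-3-(TBSO-methyl)-4-[(R)-(3,4-dimethoxyphenyl)(hydroxy)methyl]oxolan-2-one | O=C1OC[C@@H]([C@@H](O)c2ccc(OC)c(OC)c2)[C@]1(O[Si](C)(C)C(C)(C)C)CO[Si](C)(C)C(C)(C)C | intermediate (not isolated)
21 | (2RS,3S,4S)-3-(TBSO)-3-(TBSO-methyl)-4-[(R)-(3,4-dimethoxyphenyl)(hydroxy)methyl]oxolan-2-ol (lactol anomers) | OC1OC[C@@H]([C@@H](O)c2ccc(OC)c(OC)c2)[C@]1(O[Si](C)(C)C(C)(C)C)CO[Si](C)(C)C(C)(C)C | intermediate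
22 | (2S,3S,4R)-2-(TBSO)-2-(TBSO-methyl)-4-(3,4-dimethoxyphenyl)-4-hydroxy-3-(hydroxymethyl)butanal | O=C[C@@](O[Si](C)(C)C(C)(C)C)(CO[Si](C)(C)C(C)(C)C)[C@@H](CO)[C@@H](O)c1ccc(OC)c(OC)c1 | intermediate (not isolated)
23 | (1S,2S,3S,4R)-2-(TBSO)-2-(TBSO-methyl)-1,4-bis(3,4-dimethoxyphenyl)-3-(hydroxymethyl)butane-1,4-diol | COc1ccc(cc1OC)[C@H](O)[C@H](CO)[C@](O[Si](C)(C)C(C)(C)C)(CO[Si](C)(C)C(C)(C)C)[C@@H](O)c2ccc(OC)c(OC)c2 | intermediate
24 | (1S,2S,3S,4R)-2-(TBSO)-1,4-bis(3,4-dimethoxyphenyl)-2,3-bis(hydroxymethyl)butane-1,4-diol | COc1ccc(cc1OC)[C@H](O)[C@H](CO)[C@](O[Si](C)(C)C(C)(C)C)(CO)[C@@H](O)c2ccc(OC)c(OC)c2 | intermediate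
25 | (1S,2S,3S,4R)-2-(TBSO)-1,4-bis(3,4-dimethoxyphenyl)-2,3-bis[(4-methylphenyl)sulfonyloxymethyl]butane-1,4-diol (key-step precursor) | COc1ccc(cc1OC)[C@H](O)[C@H](COS(=O)(=O)c2ccc(C)cc2)[C@](O[Si](C)(C)C(C)(C)C)(COS(=O)(=O)c3ccc(C)cc3)[C@@H](O)c4ccc(OC)c(OC)c4 | intermediate
26 | {(2S,3S,4S)-3-(TBSO)-2-(3,4-dimethoxyphenyl)-4-[(R)-(3,4-dimethoxyphenyl)(hydroxy)methyl]oxolan-3-yl}methyl 4-methylbenzenesulfonate (ring B closed) | COc1ccc(cc1OC)[C@H](O)[C@@H]2CO[C@@H](c3ccc(OC)c(OC)c3)[C@@]2(O[Si](C)(C)C(C)(C)C)COS(=O)(=O)c4ccc(C)cc4 | intermediate (not isolated)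
27 | tert-butyl{[(1S,2S,5S,6R)-2,6-bis(3,4-dimethoxyphenyl)-3,7-dioxabicyclo[3.3.0]octan-1-yl]oxy}dimethylsilane (key-step product) | COc1ccc(cc1OC)[C@@H]2OC[C@]3(O[Si](C)(C)C(C)(C)C)[C@H](c4ccc(OC)c(OC)c4)OC[C@@H]23 | intermediate
28 | (1S,2S,5S,6R)-2,6-bis(3,4-dimethoxyphenyl)-3,7-dioxabicyclo[3.3.0]octan-1-ol | COc1ccc([C@@H]2OC[C@]3(O)[C@H](c4ccc(OC)c(OC)c4)OC[C@@H]23)cc1OC | target

Total step count: 18. Longest linear sequence: 16 steps (steps 1–3, 5–9 and 11–18 from (R)-but-3-yn-2-ol; steps 4 and 10 are one-step side branches).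

Steps most likely to fail

Step 17. The second displacement, at the neopentyl C8 and against the strain of the trans fusion, may be slower than transfer of the silyl group from O1 to the C6 alkoxide followed by oxirane closure at C8, or slower than intermolecular reaction. The fallback avoids sulfonates and free alkoxides altogether and sets out from tetraol 24. A double Mitsunobu cyclodehydration (PPh3, diisopropyl azodicarboxylate, THF, 0 °C → reflux; (cyanomethylene)tributylphosphorane in toluene at 90 °C if the second ring stalls) activates the two primary hydroxyls as oxyphosphonium ions under neutral conditions. The benzylic hydroxyls then displace them with retention at C2 and C6, by way of the ring B monocyclic diol (2S,3S,4S)-3-(TBSO)-2-(3,4-dimethoxyphenyl)-4-[(R)-(3,4-dimethoxyphenyl)(hydroxy)methyl]-3-(hydroxymethyl)oxolane F1. The route is rejoined at 27, so that steps 16 and 17 are replaced.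

Step 14. The aryl addition may show poor facial selectivity if metal-bridged arrangements involving the C4 and C6 alkoxides compete with the polar Felkin–Anh pathway, and the silyl group may shift from O1 to the new C2 alkoxide if the mixture warms. The fallback sets C2 by reagent-controlled hydride delivery instead of substrate-controlled aryl delivery and sets out from ketone 19. NaBH4 (MeOH–THF, −40 °C) reduces only the ketone and hydroxy lactone 20 is isolated. (3,4-Dimethoxyphenyl)lithium F2 (from 16 and n-BuLi, THF, −78 °C, 2.2 equiv) adds once to the lactone carbonyl, and the tetrahedral adduct collapses on work-up to the γ-hydroxy aryl ketone (2S,3S,4R)-2-(TBSO)-2-(TBSO-methyl)-1,4-bis(3,4-dimethoxyphenyl)-4-hydroxy-3-(hydroxymethyl)butan-1-one F3. Corey–Bakshi–Shibata reduction with the B-methyl oxazaborolidine (enantiomer chosen for the required C2 configuration) and BH3·SMe2 (THF, −20 °C) should then deliver hydride to the face that gives the S carbinol. The route is rejoined at triol 23.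

Step 6. The dioxolane enolate may undergo β-elimination (ring opening) before it is silylated, the ketene acetal geometry may be incompletely controlled, or a boat transition state may compete; each would lower the yield or the C1/C5 ratio. The fallback builds C5 and C1 in two separate stereocontrolled events and sets out from allylic alcohol 4. A Johnson–Claisen rearrangement (MeC(OEt)3, cat. EtCO2H, 140 °C) sets C5 by the same chair-type chirality transfer and gives ethyl (3R,4E)-3-(TBSO-methyl)hex-4-enoate F4. Bu4NF in THF removes the silyl group and the alkoxide lactonises to (4R)-4-[(1E)-prop-1-en-1-yl]oxolan-2-one F5. Enolate hydroxylation (LiN(SiMe3)2, then 2-(phenylsulfonyl)-3-phenyloxaziridine, THF, −78 °C) gives (4R)-3-hydroxy-4-[(1E)-prop-1-en-1-yl]oxolan-2-one F6, which is silylated (t-BuMe2SiOTf, 2,6-lutidine) to (4R)-3-(TBSO)-4-[(1E)-prop-1-en-1-yl]oxolan-2-one F7. Aldol reaction of the enolate of this silyl ether (LiN(i-Pr)2, THF, −78 °C) with monomeric formaldehyde takes place anti to the propenyl group on C5 and sets C1 in (3S,4R)-3-(TBSO)-3-(hydroxymethyl)-4-[(1E)-prop-1-en-1-yl]oxolan-2-one F8. t-BuMe2SiCl and imidazole then give 13, where the route is rejoined; steps 4 to 8 are replaced.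

Further compounds
F1 | step 17 | (2S,3S,4S)-3-(TBSO)-2-(3,4-dimethoxyphenyl)-4-[(R)-(3,4-dimethoxyphenyl)(hydroxy)methyl]-3-(hydroxymethyl)oxolane | COc1ccc(cc1OC)[C@H](O)[C@@H]2CO[C@@H](c3ccc(OC)c(OC)c3)[C@@]2(O[Si](C)(C)C(C)(C)C)CO
F2 | step 14 | (3,4-dimethoxyphenyl)lithium | [Li]c1ccc(OC)c(OC)c1
F3 | step 14 | (2S,3S,4R)-2-(TBSO)-2-(TBSO-methyl)-1,4-bis(3,4-dimethoxyphenyl)-4-hydroxy-3-(hydroxymethyl)butan-1-one | COc1ccc(cc1OC)[C@H](O)[C@H](CO)[C@](O[Si](C)(C)C(C)(C)C)(CO[Si](C)(C)C(C)(C)C)C(=O)c2ccc(OC)c(OC)c2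
F4 | step 6 | ethyl (3R,4E)-3-(TBSO-methyl)hex-4-enoate | CCOC(=O)C[C@@H](CO[Si](C)(C)C(C)(C)C)/C=C/C
F5 | step 6 | (4R)-4-[(1E)-prop-1-en-1-yl]oxolan-2-one | O=C1OC[C@@H](/C=C/C)C1
F6 | step 6 | (4R)-3-hydroxy-4-[(1E)-prop-1-en-1-yl]oxolan-2-one (epimers at C-3) | O=C1OC[C@@H](/C=C/C)C1O
F7 | step 6 | (4R)-3-(TBSO)-4-[(1E)-prop-1-en-1-yl]oxolan-2-one (epimers at C-3) | O=C1OC[C@@H](/C=C/C)C1O[Si](C)(C)C(C)(C)C
F8 | step 6 | (3S,4R)-3-(TBSO)-3-(hydroxymethyl)-4-[(1E)-prop-1-en-1-yl]oxolan-2-one | O=C1OC[C@@H](/C=C/C)[C@]1(O[Si](C)(C)C(C)(C)C)CO
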